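The plan rests on cutting the O1–C8a bond of ring C. Ring A carries the 6,7,8-trimethoxy pattern of a gallate, so its two remaining oxygenated positions, C5 and C8a on either side of C4a, become interchangeable when both start as bromides. The precursor is therefore a 2-methoxy-1,3-diketone that links a 2,6-dibromo-3,4,5-trimethoxyphenyl ketone (ring A) to a 3,5-bis(benzyloxy)-4-methoxyphenyl ketone (ring B). Copper-catalysed intramolecular O-arylation of its enolate by either bromide closes the pyranone in one operation. The other bromine is left at C5, peri to the C4 carbonyl, where it is exchanged for hydroxyl before the benzyl ethers are removed.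

Key step: step 6

Remark: the target is achiral; the only stereogenic carbons on the way (the methoxy-bearing carbon of the keto ester and of the diketone) are racemic and enolizable, so no stereocontrol is needed.

Step 1
Reactants: 1 3,4,5-trimethoxybenzoic acid
Product: 2 2,6-dibromo-3,4,5-trimethoxybenzoic acid
Conditions: Br2 (2.2 equiv), AcOH, 25 to 50 °C
Reagents that add atoms: bromine, BrBr
Why: Electrophilic aromatic bromination: C2 and C6 are the only free ring positions, each ortho and para to a methoxy group, so two equivalents of bromine should substitute both, while the protonated carboxyl group in acetic acid resists ipso bromodecarboxylation.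

Step 2
Reactants: 3 methyl 3,5-dihydroxy-4-methoxybenzoate
Product: 4 methyl 3,5-bis(benzyloxy)-4-methoxybenzoate
Conditions: BnBr (2.3 equiv), K2CO3 (3 equiv), DMF, 60 °C
Reagents that add atoms: benzyl bromide, BrCc1ccccc1
Why: Williamson ether synthesis: carbonate deprotonates the two equivalent phenols, which displace bromide from benzyl bromide, and the methyl ester is untouched.

Step 3
Reactants: 4 methyl 3,5-bis(benzyloxy)-4-methoxybenzoate; 5 methyl methoxyacetate
Product: 6 racemic methyl 3-[3,5-bis(benzyloxy)-4-methoxyphenyl]-2-methoxy-3-oxopropanoate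
Conditions: 5 (2.5 equiv), LiN(i-Pr)2 (2.4 equiv), THF, −78 °C; then 4 (1 equiv), −78 to 0 °C; aq. NH4Cl
Reagents that add atoms: none
Why: Crossed Claisen condensation: the preformed lithium enolate of 5 can only be acylated by the non-enolizable benzoate 4, the excess enolate deprotonates the keto ester and makes the step irreversible, and the new C2 stereocentre forms racemic and is removed in step 4.

Step 4
Reactants: 6 racemic methyl 3-[3,5-bis(benzyloxy)-4-methoxyphenyl]-2-methoxy-3-oxopropanoate
Product: 7 1-[3,5-bis(benzyloxy)-4-methoxyphenyl]-2-methoxyethan-1-one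
Conditions: LiCl (2 equiv), H2O (2 equiv), DMSO, 120 °C
Reagents that add atoms: none
Why: Krapcho dealkoxycarbonylation: chloride demethylates the β-keto methyl ester, the carboxylate loses CO2 and the enolate is protonated by water, under near-neutral conditions that the benzyl and methyl aryl ethers should tolerate.

Step 5
Reactants: 2 2,6-dibromo-3,4,5-trimethoxybenzoic acid; 7 1-[3,5-bis(benzyloxy)-4-methoxyphenyl]-2-methoxyethan-1-one
Product: 9 racemic 1-(2,6-dibromo-3,4,5-trimethoxyphenyl)-3-[3,5-bis(benzyloxy)-4-methoxyphenyl]-2-methoxypropane-1,3-dione, via 2,6-dibromo-3,4,5-trimethoxybenzoyl chloride 8 (not isolated)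
Conditions: 2, (COCl)2 (1.5 equiv), cat. DMF, CH2Cl2, rt, then evaporation; crude 8, 7, MgBr2·OEt2 (2.5 equiv), i-Pr2NEt (3 equiv), CH2Cl2, rt; aq. HCl
Reagents that add atoms: oxalyl chloride, ClC(=O)C(Cl)=O (its chlorine is carried only by intermediate 8 and is lost again on C-acylation)
Why: Acid chloride formation through the Vilsmeier chloroiminium is followed by a Claisen-type C-acylation under soft enolization: magnesium chelates the carbonyl and α-methoxy oxygens of 7, the amine removes the acidified α-proton, and the magnesium enolate is acylated at carbon to a chelated diketonate that resists a second acylation; the new C2 centre is racemic and enolizable and disappears in step 6.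

Step 6
Reactants: 9 racemic 1-(2,6-dibromo-3,4,5-trimethoxyphenyl)-3-[3,5-bis(benzyloxy)-4-methoxyphenyl]-2-methoxypropane-1,3-dione
Product: 10 2-[3,5-bis(benzyloxy)-4-methoxyphenyl]-5-bromo-3,6,7,8-tetramethoxy-4H-chromen-4-one
Conditions: CuI (10 mol%), 1,10-phenanthroline (20 mol%), Cs2CO3 (2 equiv), dry 1,4-dioxane (0.05 M), 100 °C, Ar
Reagents that add atoms: none
Why: Carbonate generates the enolate of the 2-methoxy-1,3-diketone, whose ring B side oxygen binds monovalent copper; rotation about the C3–C4 bond places an ortho C–Br of ring A next to the metal, oxidative addition gives a trivalent aryl copper alkoxide, and C–O reductive elimination forms O1–C8a and releases the catalyst. The closest known reaction type is the copper-catalysed intramolecular Ullmann O-arylation that turns 1-(2-bromoaryl)-1,3-diketones into chromones and flavones. Ring C closes as a six-membered ring by attack of the enolate oxygen on an aromatic sp2 carbon, a 6-exo-type closure in which the only bond made is O1–C8a. No stereocentre is formed, and the racemic C2 centre of 9 is erased on enolization. The step needs O- over C-arylation and a single defined halogen: attack through carbon or through the proximal oxygen would give four-membered rings, so only the distal oxygen can reach, and the two bromines are interchanged by rotation about the C4–C4a bond, so either gives the same 5-bromoflavone. Catalysis is required because the electron-rich aroyl ring, substituted at both ortho positions, does not undergo uncatalysed nucleophilic aromatic substitution.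

Step 7
Reactants: 10 2-[3,5-bis(benzyloxy)-4-methoxyphenyl]-5-bromo-3,6,7,8-tetramethoxy-4H-chromen-4-one
Product: 11 2-[3,5-bis(benzyloxy)-4-methoxyphenyl]-5-hydroxy-3,6,7,8-tetramethoxy-4H-chromen-4-one
Conditions: Cu(acac)2 (10 mol%), N,N'-bis(4-hydroxy-2,6-dimethylphenyl)oxalamide (10 mol%), LiOH·H2O (2.5 equiv), DMSO/H2O 4:1, 80 °C; then 1 M HCl
Reagents that add atoms: lithium hydroxide, [Li+].[OH-]
Why: Copper-catalysed Ullmann-type hydroxylation of an aryl bromide: the C4 carbonyl peri to C5 coordinates copper and speeds oxidative addition into C5–Br, and the product forms as a chelated phenoxide that is shielded from further attack until it is acidified.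

Step 8
Reactants: 11 2-[3,5-bis(benzyloxy)-4-methoxyphenyl]-5-hydroxy-3,6,7,8-tetramethoxy-4H-chromen-4-one
Product: 12 5,3',5'-trihydroxy-3,6,7,8,4'-pentamethoxyflavone
Conditions: H2 (1 atm), 10% Pd/C, EtOAc/MeOH 1:1, rt
Reagents that add atoms: none
Why: Catalytic hydrogenolysis of the two aryl benzyl ethers over palladium; the tetrasubstituted C2–C3 double bond of the vinylogous ester and the aryl methyl ethers should be inert at one atmosphere and room temperature.

Compound list

1 | 3,4,5-trimethoxybenzoic acid | COc1cc(cc(OC)c1OC)C(=O)O | starting material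
2 | 2,6-dibromo-3,4,5-trimethoxybenzoic acid | OC(=O)c1c(Br)c(OC)c(OC)c(OC)c1Br | intermediate
3 | methyl 3,5-dihydroxy-4-methoxybenzoate | COC(=O)c1cc(O)c(OC)c(O)c1 | starting material
4 | methyl 3,5-bis(benzyloxy)-4-methoxybenzoate | COC(=O)c1cc(OCc2ccccc2)c(OC)c(OCc2ccccc2)c1 | intermediate
5 | methyl methoxyacetate | COCC(=O)OC | starting material
6 | racemic methyl 3-[3,5-bis(benzyloxy)-4-methoxyphenyl]-2-methoxy-3-oxopropanoate | COC(C(=O)OC)C(=O)c1cc(OCc2ccccc2)c(OC)c(OCc2ccccc2)c1 | intermediate
7 | 1-[3,5-bis(benzyloxy)-4-methoxyphenyl]-2-methoxyethan-1-one | COCC(=O)c1cc(OCc2ccccc2)c(OC)c(OCc2ccccc2)c1 | intermediate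
8 | 2,6-dibromo-3,4,5-trimethoxybenzoyl chloride | ClC(=O)c1c(Br)c(OC)c(OC)c(OC)c1Br | intermediate (not isolated)
9 | racemic 1-(2,6-dibromo-3,4,5-trimethoxyphenyl)-3-[3,5-bis(benzyloxy)-4-methoxyphenyl]-2-methoxypropane-1,3-dione | COC(C(=O)c1c(Br)c(OC)c(OC)c(OC)c1Br)C(=O)c1cc(OCc2ccccc2)c(OC)c(OCc2ccccc2)c1 | intermediate
10 | 2-[3,5-bis(benzyloxy)-4-methoxyphenyl]-5-bromo-3,6,7,8-tetramethoxy-4H-chromen-4-one | COc1c(OCc2ccccc2)cc(cc1OCc1ccccc1)-c1oc2c(OC)c(OC)c(OC)c(Br)c2c(=O)c1OC | intermediate
11 | 2-[3,5-bis(benzyloxy)-4-methoxyphenyl]-5-hydroxy-3,6,7,8-tetramethoxy-4H-chromen-4-one | COc1c(OCc2ccccc2)cc(cc1OCc1ccccc1)-c1oc2c(OC)c(OC)c(OC)c(O)c2c(=O)c1OC | intermediate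
12 | 5,3',5'-trihydroxy-3,6,7,8,4'-pentamethoxyflavone | COc1c(O)cc(-c2oc3c(OC)c(OC)c(OC)c(O)c3c(=O)c2OC)cc1O | target

Total step count: 8 steps.
Longest linear sequence: 7 steps (from 3 through steps 2, 3, 4, 5, 6, 7 and 8). The ring A branch (steps 1 and 5) joins at step 5.

Steps most likely to fail

1. Step 6. Oxidative addition may stall at the crowded ortho C–Br, which is flanked by a methoxy and the acyl group. Base-induced retro-Claisen cleavage of the diketone or reductive loss of bromine could then outrun ring closure. The fallback closes ring C through a phenol, forming O1–C2 by cyclodehydration and not O1–C8a by arylation. It sets out from 2 and 7 and returns at 10.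
   - Carboxylate-directed copper hydroxylation of one bromide of 2 (CuSO4, pyridine, aq. NaOH, 95 °C) should give 2-bromo-6-hydroxy-3,4,5-trimethoxybenzoic acid F1.
   - Acetone with trifluoroacetic anhydride and trifluoroacetic acid should convert this into the acetonide 5-bromo-6,7,8-trimethoxy-2,2-dimethyl-4H-1,3-benzodioxin-4-one F2.
   - The lithium enolate of 7 (LiN(SiMe3)2, THF, −78 to 0 °C) should open the lactone carbonyl with loss of acetone to give racemic 1-(2-bromo-6-hydroxy-3,4,5-trimethoxyphenyl)-3-[3,5-bis(benzyloxy)-4-methoxyphenyl]-2-methoxypropane-1,3-dione F3.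
   - Acid-catalysed cyclodehydration (TsOH, toluene, 80 °C) should then close the pyranone and rejoin the route at 10.

2. Step 7. Hydroxide may add at C2, open the pyranone and fragment the resulting diketone. The chelating 5-hydroxy-4-keto product may also bind copper and stop turnover. The fallback avoids hydroxide by bringing in the oxygen as a benzyl ether. It sets out from 10 and returns at 12.
   - Palladium-catalysed C–O coupling of 10 with benzyl alcohol ([Pd(allyl)Cl]2, RockPhos, Cs2CO3, toluene, 90 °C) should give 5-(benzyloxy)-2-[3,5-bis(benzyloxy)-4-methoxyphenyl]-3,6,7,8-tetramethoxy-4H-chromen-4-one F4.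
   - Hydrogenolysis under the conditions of step 8 should remove all three benzyl groups at once and deliver 12 directly.

3. Step 5. O-acylation of the enolate, or slow acyl transfer at the carbonyl between two ortho bromines, may divert or stall diketone formation. The fallback replaces the acylation by an aldol addition and an oxidation. It sets out from 8 and 7 and returns at 9.
   - Crude 8 is reduced with LiAlH(OtBu)3 (THF, −78 °C) to 2,6-dibromo-3,4,5-trimethoxybenzaldehyde F5.
   - The lithium enolate of 7 (LiN(i-Pr)2, THF, −78 °C) should add to this aldehyde to give 3-(2,6-dibromo-3,4,5-trimethoxyphenyl)-1-[3,5-bis(benzyloxy)-4-methoxyphenyl]-3-hydroxy-2-methoxypropan-1-one F6 as a mixture of racemic diastereomers.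
   - Both diastereomers should converge on 9 on oxidation with Dess–Martin periodinane (CH2Cl2, rt).

Further compounds

F1 | step 6 | 2-bromo-6-hydroxy-3,4,5-trimethoxybenzoic acid | OC(=O)c1c(O)c(OC)c(OC)c(OC)c1Br
F2 | step 6 | 5-bromo-6,7,8-trimethoxy-2,2-dimethyl-4H-1,3-benzodioxin-4-one | CC1(C)OC(=O)c2c(Br)c(OC)c(OC)c(OC)c2O1
F3 | step 6 | racemic 1-(2-bromo-6-hydroxy-3,4,5-trimethoxyphenyl)-3-[3,5-bis(benzyloxy)-4-methoxyphenyl]-2-methoxypropane-1,3-dione | COC(C(=O)c1c(O)c(OC)c(OC)c(OC)c1Br)C(=O)c1cc(OCc2ccccc2)c(OC)c(OCc2ccccc2)c1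
F4 | step 7 | 5-(benzyloxy)-2-[3,5-bis(benzyloxy)-4-methoxyphenyl]-3,6,7,8-tetramethoxy-4H-chromen-4-one | COc1c(OCc2ccccc2)cc(cc1OCc1ccccc1)-c1oc2c(OC)c(OC)c(OC)c(OCc3ccccc3)c2c(=O)c1OC
F5 | step 5 | 2,6-dibromo-3,4,5-trimethoxybenzaldehyde | O=Cc1c(Br)c(OC)c(OC)c(OC)c1Br
F6 | step 5 | 3-(2,6-dibromo-3,4,5-trimethoxyphenyl)-1-[3,5-bis(benzyloxy)-4-methoxyphenyl]-3-hydroxy-2-methoxypropan-1-one (mixture of racemic diastereomers) | COC(C(O)c1c(Br)c(OC)c(OC)c(OC)c1Br)C(=O)c1cc(OCc2ccccc2)c(OC)c(OCc2ccccc2)c1
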